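Target 20 ⇐ 19 (two aryl silyl ethers removed) ⇐ alkenyl iodide 9 + acyclic enal 17: one operation makes the central C2'–C3' single bond of the butadiene (C1' on isochromenone C3, C4' on oxolane C2) and closes the oxolane at O1–C2.
Enabling feature: oxolane O1–C2 is a dienylic ether bond. C2 ends the five-carbon π-array C2/C4'/C3'/C2'/C1', which is conjugated with C3=C4 of the isochromenone, so a C3' carbinol made by the union ionizes easily and the C5 oxygen closes the ring at C2 with 1,3-transposition.
9 comes from methyl orsellinate (benzene ring bought): chlorination, lateral acylation, acid closure of the pyranone ring, Takai olefination.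
17 comes from ethyl (S)-3-hydroxybutanoate: Weinreb ketone synthesis, 1,3-anti reduction (sets C3), temporary 1,3-dioxane, cross-metathesis.
Ring order: pyranone ring (step 4), temporary dioxane ring (step 10), oxolane ring (step 12).

Key step: step 12

Remark: alcohol 18 forms as both epimers at its carbinol carbon; this centre is destroyed in the same flask, so it is left undefined in the SMILES of 18.

Step 1
Reactants: 1 methyl 2,4-dihydroxy-6-methylbenzoate (methyl orsellinate)
Product: 2 methyl 3-chloro-4,6-dihydroxy-2-methylbenzoate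
Conditions: SO2Cl2 (1.05 equiv), Et2O, 0 °C to rt
Reagents that add atoms: sulfuryl chloride, O=S(=O)(Cl)Cl
Why: Electrophilic aromatic chlorination should occur at the ring carbon between the methyl-bearing and the 4-hydroxy-bearing carbons, which is para to the hydrogen-bonded 2-hydroxyl and less encumbered than the site between the two hydroxyls, as in the known chlorination of orsellinates and orcylaldehyde.

Step 2
Reactants: 2 methyl 3-chloro-4,6-dihydroxy-2-methylbenzoate
Product: 3 methyl 3-chloro-4,6-bis(methoxymethoxy)-2-methylbenzoate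
Conditions: NaH (2.5 equiv), MOMCl (2.5 equiv), DMF, 0 °C to rt
Reagents that add atoms: chloromethyl methyl ether, COCCl
Why: Williamson-type O-alkylation of both sodium phenoxides (NaH is needed for the ester-chelated hydroxyl) gives the bis(methoxymethyl) ether, which tolerates the strong base of step 3.

Step 3
Reactants: 3 methyl 3-chloro-4,6-bis(methoxymethoxy)-2-methylbenzoate; 4 ethyl 2,2-diethoxyacetate
Product: 5 methyl 3-chloro-2-(3,3-diethoxy-2-oxopropyl)-4,6-bis(methoxymethoxy)benzoate
Conditions: LiN(iPr)2 (2.2 equiv), THF, −78 °C; then 4, −78 °C; aq. NH4Cl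
Reagents that add atoms: none
Why: Lateral lithiation of the o-toluate gives a benzylic anion stabilized by the ortho ester, which undergoes Claisen-type C-acylation by ester 4, while the second equivalent of base converts the product ketone into its enolate and so prevents a second addition.

Step 4
Reactants: 5 methyl 3-chloro-2-(3,3-diethoxy-2-oxopropyl)-4,6-bis(methoxymethoxy)benzoate
Product: 6 5-chloro-6,8-dihydroxy-1-oxo-1H-isochromene-3-carbaldehyde
Conditions: 3 M aq. HCl, THF, 60 °C
Reagents that add atoms: water, O
Why: Acid hydrolysis of the two methoxymethyl ethers and of the diethyl acetal, together with acid-catalysed enol lactonization (6-exo-trig attack of the ketone enol oxygen on the ester carbonyl with loss of methanol), should close the pyranone ring and deliver the 3-formylisochromenone in one cascade.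

Step 5
Reactants: 6 5-chloro-6,8-dihydroxy-1-oxo-1H-isochromene-3-carbaldehyde
Product: 7 6,8-bis[(tert-butyldimethylsilyl)oxy]-5-chloro-1-oxo-1H-isochromene-3-carbaldehyde
Conditions: TBSOTf (2.5 equiv), 2,6-lutidine, CH2Cl2, −78 to 0 °C
Reagents that add atoms: tert-butyldimethylsilyl trifluoromethanesulfonate, CC(C)(C)[Si](C)(C)OS(=O)(=O)C(F)(F)F
Why: Silylation with the silyl triflate and a hindered base protects both phenols, including the one hydrogen-bonded to the lactone carbonyl, as fluoride-labile ethers that are inert to the chromium reagents of steps 6 and 12.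

Step 6
Reactants: 7 6,8-bis[(tert-butyldimethylsilyl)oxy]-5-chloro-1-oxo-1H-isochromene-3-carbaldehyde; 8 iodoform
Product: 9 6,8-bis[(tert-butyldimethylsilyl)oxy]-5-chloro-3-[(E)-2-iodoethenyl]-1H-isochromen-1-one
Conditions: 8 (2 equiv), CrCl2 (6 equiv), THF, 0 °C to rt, dark
Reagents that add atoms: none
Why: Takai olefination, in which the gem-dichromium species formed from CHI3 and CrCl2 adds to the aldehyde and eliminates to give the E alkenyl iodide selectively without touching the lactone or the aryl chloride.

Step 7
Reactants: 10 ethyl (S)-3-hydroxybutanoate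
Product: 11 (S)-3-hydroxy-N-methoxy-N-methylbutanamide
Conditions: MeNH(OMe)·HCl, iPrMgCl, THF, −20 to 0 °C
Reagents that add atoms: N,O-dimethylhydroxylamine hydrochloride, CNOC.Cl
Why: Aminolysis of the ester by the chloromagnesium amide of N,O-dimethylhydroxylamine (Weinreb amide formation) proceeds without protection of the hydroxyl and leaves the stereocenter untouched.

Step 8
Reactants: 11 (S)-3-hydroxy-N-methoxy-N-methylbutanamide; 12 vinylmagnesium bromide
Product: 13 (S)-5-hydroxyhex-1-en-3-one
Conditions: CH2=CHMgBr (3 equiv), THF, 0 °C; inverse quench into cold 1 M aq. HCl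
Reagents that add atoms: none
Why: Weinreb ketone synthesis, in which the Grignard reagent adds only once because the chelated tetrahedral intermediate survives until the cold acidic inverse quench, which also suppresses conjugate addition of the released amine to the enone.

Step 9
Reactants: 13 (S)-5-hydroxyhex-1-en-3-one
Product: 14 (3R,5S)-hex-1-ene-3,5-diol
Conditions: Me4NBH(OAc)3, MeCN/AcOH (1:1), −30 °C
Reagents that add atoms: none
Why: Evans-Saksena directed reduction, in which the hydroxyl exchanges onto boron and delivers hydride intramolecularly through a chair-like transition state, should set the new carbinol center (3R) 1,3-anti to the existing one.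

Step 10
Reactants: 14 (3R,5S)-hex-1-ene-3,5-diol
Product: 15 (4R,6S)-4-ethenyl-2,2,6-trimethyl-1,3-dioxane
Conditions: Me2C(OMe)2, PPTS (cat.), CH2Cl2, rt
Reagents that add atoms: 2,2-dimethoxypropane, COC(C)(C)OC
Why: Acid-catalysed transketalization ties the anti-1,3-diol into an isopropylidene acetal, a temporary ring that blocks oxa-Michael addition to the enal made in step 11 and later hands its two oxygen atoms to the oxolane and the C3 hydroxyl.

Step 11
Reactants: 15 (4R,6S)-4-ethenyl-2,2,6-trimethyl-1,3-dioxane; 16 (E)-but-2-enal (crotonaldehyde)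
Product: 17 (E)-3-[(4R,6S)-2,2,6-trimethyl-1,3-dioxan-4-yl]prop-2-enal
Conditions: 16 (5 equiv), second-generation Hoveyda-Grubbs catalyst RuCl2(H2IMes)(=CH-C6H4-2-OiPr) (5 mol%), CH2Cl2, 40 °C
Reagents that add atoms: none
Why: Olefin cross-metathesis of the terminal alkene with excess crotonaldehyde should give the conjugated enal with the thermodynamically favored E geometry and does not affect the allylic stereocenter.

Step 12
Reactants: 9 6,8-bis[(tert-butyldimethylsilyl)oxy]-5-chloro-3-[(E)-2-iodoethenyl]-1H-isochromen-1-one; 17 (E)-3-[(4R,6S)-2,2,6-trimethyl-1,3-dioxan-4-yl]prop-2-enal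
Product: 19 6,8-bis[(tert-butyldimethylsilyl)oxy]-5-chloro-3-[(1E,3E)-4-[(2S,3R,5S)-3-hydroxy-5-methyloxolan-2-yl]buta-1,3-dien-1-yl]-1H-isochromen-1-one, via bis-allylic alcohol 18 (not isolated)
Conditions: 17 (1.3 equiv), CrCl2 (4 equiv), NiCl2 (2 mol%), DMF/THF, rt; then air (to oxidize the remaining CrCl2), 1 M aq. HCl, rt
Reagents that add atoms: none
Why: NiCl2 is reduced by CrCl2 to zerovalent nickel, which inserts into the C–I bond of 9 with retention of the E geometry and passes the alkenyl group to trivalent chromium; this alkenylchromium adds 1,2 to the aldehyde of 17 and so makes the C2'–C3' bond (Nozaki-Hiyama-Kishi reaction), giving 18 as both carbinol epimers. On acidification 18 should ionize at its doubly allylic C3' carbinol to a pentadienyl cation that is further stabilized by conjugation with C3=C4 of the isochromenone; the dioxane oxygen on the methyl-bearing carbon (directly, or after hydrolysis of the acetal) captures the cation terminus next to the dioxane in a 5-exo-trig closure of the oxolane, and the acetal carbon leaves as acetone to free the C3 hydroxyl. The closest known reaction types are the Nozaki-Hiyama-Kishi coupling of alkenyl iodides with enals and the acid- or Re2O7-mediated ionizing cycloetherification of allylic alcohols with 1,3-transposition. The new stereocenter C2 is controlled by the adjacent C3 center: with the C3–H bond eclipsing the cation plane (minimal allylic 1,3-strain) the dienyl group ends up trans to the C3 oxygen, and because the dienylic ether can re-ionize, the 2,3-trans (2S) isomer should also be the thermodynamic product, while the carbinol configuration of 18 is erased (stereoconvergence). The step needs 1,2- rather than 1,4-addition (intrinsic to organochromium reagents), oxygen attack at C2 rather than at the other cation termini (only this gives a five-membered ring and the fully conjugated arene-triene), and E geometry at both alkenes (retention at C1'=C2', extended cation geometry at C3'=C4'). Oxidizing the residual divalent chromium before acidification prevents reduction of transient allylic chlorides, and the aryl silyl ethers, the lactone and the aryl chloride should be inert to both stages.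

Step 13
Reactants: 19 6,8-bis[(tert-butyldimethylsilyl)oxy]-5-chloro-3-[(1E,3E)-4-[(2S,3R,5S)-3-hydroxy-5-methyloxolan-2-yl]buta-1,3-dien-1-yl]-1H-isochromen-1-one
Product: 20 5-chloro-6,8-dihydroxy-3-[(1E,3E)-4-[(2S,3R,5S)-3-hydroxy-5-methyloxolan-2-yl]buta-1,3-dien-1-yl]-1H-isochromen-1-one
Conditions: Bu4NF, AcOH, THF, 0 °C
Reagents that add atoms: none
Why: Fluoride cleaves the two aryl silyl ethers (desilylation) while acetic acid buffers the phenoxides, so that the lactone, the dienyl ether and the secondary alcohol should be left untouched.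

Compound list
1 | methyl 2,4-dihydroxy-6-methylbenzoate (methyl orsellinate) | COC(=O)c1c(C)cc(O)cc1O | starting material
2 | methyl 3-chloro-4,6-dihydroxy-2-methylbenzoate | COC(=O)c1c(C)c(Cl)c(O)cc1O | intermediate
3 | methyl 3-chloro-4,6-bis(methoxymethoxy)-2-methylbenzoate | COC(=O)c1c(C)c(Cl)c(OCOC)cc1OCOC | intermediate
4 | ethyl 2,2-diethoxyacetate | CCOC(=O)C(OCC)OCC | starting material
5 | methyl 3-chloro-2-(3,3-diethoxy-2-oxopropyl)-4,6-bis(methoxymethoxy)benzoate | CCOC(OCC)C(=O)Cc1c(Cl)c(OCOC)cc(OCOC)c1C(=O)OC | intermediate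
6 | 5-chloro-6,8-dihydroxy-1-oxo-1H-isochromene-3-carbaldehyde | O=Cc1cc2c(Cl)c(O)cc(O)c2c(=O)o1 | intermediate
7 | 6,8-bis[(tert-butyldimethylsilyl)oxy]-5-chloro-1-oxo-1H-isochromene-3-carbaldehyde | O=Cc1cc2c(Cl)c(O[Si](C)(C)C(C)(C)C)cc(O[Si](C)(C)C(C)(C)C)c2c(=O)o1 | intermediate
8 | iodoform (triiodomethane) | IC(I)I | starting material
9 | 6,8-bis[(tert-butyldimethylsilyl)oxy]-5-chloro-3-[(E)-2-iodoethenyl]-1H-isochromen-1-one | I/C=C/c1cc2c(Cl)c(O[Si](C)(C)C(C)(C)C)cc(O[Si](C)(C)C(C)(C)C)c2c(=O)o1 | intermediate
10 | ethyl (S)-3-hydroxybutanoate | C[C@H](O)CC(=O)OCC | starting material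
11 | (S)-3-hydroxy-N-methoxy-N-methylbutanamide | C[C@H](O)CC(=O)N(C)OC | intermediate
12 | vinylmagnesium bromide (ethenylmagnesium bromide) | C=C[Mg]Br | starting material
13 | (S)-5-hydroxyhex-1-en-3-one | C[C@H](O)CC(=O)C=C | intermediate
14 | (3R,5S)-hex-1-ene-3,5-diol | C[C@H](O)C[C@@H](O)C=C | intermediate
15 | (4R,6S)-4-ethenyl-2,2,6-trimethyl-1,3-dioxane | C[C@H]1C[C@H](C=C)OC(C)(C)O1 | intermediate
16 | (E)-but-2-enal (crotonaldehyde) | C/C=C/C=O | starting material
17 | (E)-3-[(4R,6S)-2,2,6-trimethyl-1,3-dioxan-4-yl]prop-2-enal | C[C@H]1C[C@H](/C=C/C=O)OC(C)(C)O1 | intermediate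
18 | 6,8-bis[(tert-butyldimethylsilyl)oxy]-5-chloro-3-[(1E,4E)-3-hydroxy-5-[(4R,6S)-2,2,6-trimethyl-1,3-dioxan-4-yl]penta-1,4-dien-1-yl]-1H-isochromen-1-one (both carbinol epimers) | C[C@H]1C[C@H](/C=C/C(O)/C=C/c2cc3c(Cl)c(O[Si](C)(C)C(C)(C)C)cc(O[Si](C)(C)C(C)(C)C)c3c(=O)o2)OC(C)(C)O1 | intermediate
19 | 6,8-bis[(tert-butyldimethylsilyl)oxy]-5-chloro-3-[(1E,3E)-4-[(2S,3R,5S)-3-hydroxy-5-methyloxolan-2-yl]buta-1,3-dien-1-yl]-1H-isochromen-1-one | C[C@H]1C[C@@H](O)[C@H](/C=C/C=C/c2cc3c(Cl)c(O[Si](C)(C)C(C)(C)C)cc(O[Si](C)(C)C(C)(C)C)c3c(=O)o2)O1 | intermediate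
20 | 5-chloro-6,8-dihydroxy-3-[(1E,3E)-4-[(2S,3R,5S)-3-hydroxy-5-methyloxolan-2-yl]buta-1,3-dien-1-yl]-1H-isochromen-1-one | C[C@H]1C[C@@H](O)[C@H](/C=C/C=C/c2cc3c(Cl)c(O)cc(O)c3c(=O)o2)O1 | target

Total step count: 13. Longest linear sequence: 8 steps (steps 1 to 6, 12 and 13); the second arm (steps 7 to 11) has 5 steps before the union.

Steps most likely to fail

Step 12. The one-flask operation may stall after the coupling, or the cation may be captured with poor facial selectivity at C2, or be diverted into elimination, hydration or reduction by residual divalent chromium. The fallback closes the oxolane before the coupling and makes the same carbon-carbon bond by a Heck reaction. It sets out from 17: Luche reduction (NaBH4, CeCl3·7H2O, MeOH) should give (E)-3-[(4R,6S)-2,2,6-trimethyl-1,3-dioxan-4-yl]prop-2-en-1-ol F1. Aqueous AcOH removes the acetal to give (2E,4R,6S)-hept-2-ene-1,4,6-triol F2. Dehydrative cyclization catalysed by PdCl2(MeCN)2 (oxypalladation with allylic transposition by divalent palladium) should give (2S,3R,5S)-2-ethenyl-5-methyloxolan-3-ol F3. Heck coupling of F3 with 9 (Pd(OAc)2, Ag2CO3, DMF) joins the terminal alkene carbon to the iodide-bearing carbon and comes back to the route at 19.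

Step 4. The three acid-driven events may run in the wrong order: early unmasking of the aldehyde next to the ketone would expose a 1,2-dicarbonyl unit to hydration and self-condensation before the lactone closes. The fallback builds the ring first on a methyl ketone and oxidizes afterwards. It sets out from 3: lateral lithiation with LiN(iPr)2 and acylation with N-methoxy-N-methylacetamide should give methyl 3-chloro-4,6-bis(methoxymethoxy)-2-(2-oxopropyl)benzoate F4. Aqueous HCl should then give 5-chloro-6,8-dihydroxy-3-methyl-1H-isochromen-1-one F5. Silylation (TBSOTf, 2,6-lutidine) should give 6,8-bis[(tert-butyldimethylsilyl)oxy]-5-chloro-3-methyl-1H-isochromen-1-one F6. Riley oxidation of the 3-methyl group with SeO2 in dioxane at reflux comes back to the route at 7.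

Step 8. The β-hydroxy vinyl ketone may be lost to conjugate addition of the released amine during the quench, to polymerization or to retro-aldol cleavage. The fallback carries the two carbons as a silyl alkyne and unveils the alkene only after the reduction. It sets out from 11: addition of LiC≡CSiMe3 should give (S)-5-hydroxy-1-(trimethylsilyl)hex-1-yn-3-one F7. Evans-Saksena reduction with Me4NBH(OAc)3 should give (3R,5S)-1-(trimethylsilyl)hex-1-yne-3,5-diol F8. K2CO3 in MeOH should give (3R,5S)-hex-1-yne-3,5-diol F9. Semihydrogenation (H2, Lindlar catalyst: Pd on CaCO3 poisoned with Pb(OAc)2, quinoline) comes back to the route at 14.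

Further compounds
F1 | step 12 | (E)-3-[(4R,6S)-2,2,6-trimethyl-1,3-dioxan-4-yl]prop-2-en-1-ol | C[C@H]1C[C@H](/C=C/CO)OC(C)(C)O1
F2 | step 12 | (2E,4R,6S)-hept-2-ene-1,4,6-triol | C[C@H](O)C[C@@H](O)/C=C/CO
F3 | step 12 | (2S,3R,5S)-2-ethenyl-5-methyloxolan-3-ol | C[C@H]1C[C@@H](O)[C@H](C=C)O1
F4 | step 4 | methyl 3-chloro-4,6-bis(methoxymethoxy)-2-(2-oxopropyl)benzoate | COC(=O)c1c(CC(C)=O)c(Cl)c(OCOC)cc1OCOC
F5 | step 4 | 5-chloro-6,8-dihydroxy-3-methyl-1H-isochromen-1-one | Cc1cc2c(Cl)c(O)cc(O)c2c(=O)o1
F6 | step 4 | 6,8-bis[(tert-butyldimethylsilyl)oxy]-5-chloro-3-methyl-1H-isochromen-1-one | Cc1cc2c(Cl)c(O[Si](C)(C)C(C)(C)C)cc(O[Si](C)(C)C(C)(C)C)c2c(=O)o1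
F7 | step 8 | (S)-5-hydroxy-1-(trimethylsilyl)hex-1-yn-3-one | C[C@H](O)CC(=O)C#C[Si](C)(C)C
F8 | step 8 | (3R,5S)-1-(trimethylsilyl)hex-1-yne-3,5-diol | C[C@H](O)C[C@@H](O)C#C[Si](C)(C)C
F9 | step 8 | (3R,5S)-hex-1-yne-3,5-diol | C[C@H](O)C[C@@H](O)C#C
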